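Start from the leftover. Take the last eta reading from the charge and 0.263 M of starting material, the limiting reagent, remains unconverted at 62 min. Yet that run's target rose by 0.0240 M over the last 19.0 min.

the same everywhere: free catalyst 0.0150 M

| flask | starting material | partner | time |
|---|---|---|---|
| eta | 0.500 M | 1.25 M |  |
| alpha | 0.750 M | 1.25 M |  |
| epsilon | 0.500 M | 1.90 M |  |
| beta | 0.500 M | 2.60 M | 62 min |

| run | time / min | [target] / M |
|---|---|---|
| eta run | 4.7 | 0.049 |
| eta run | 14 | 0.119 |
| eta run | 27 | 0.187 |
| eta run | 43 | 0.213 |
| eta run | 62 | 0.237 |
| alpha run | 4.7 | 0.057 |
| alpha run | 14 | 0.137 |
| alpha run | 27 | 0.210 |
| alpha run | 43 | 0.258 |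
| alpha run | 62 | 0.269 |
| epsilon run | 4.7 | 0.065 |
| epsilon run | 14 | 0.168 |
| epsilon run | 27 | 0.236 |
| epsilon run | 43 | 0.278 |
| epsilon run | 62 | 0.285 |

(readings scatter by 0.004 M)

* the power of [starting material] that the first rate follows, about the charge of the eta run; measure it at two percent of starting material made into target (one fixed amount of target, the same in the runs compared)
* the power of [partner] that the first rate follows, about the charge of the eta run; measure it at two percent of starting material made into target
* target in the beta run at 62 min, as a share of the starting material charged

- Overall: starting material + partner -> target, with free catalyst as catalyst.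
- Constant volume, constant temperature.
- The analysis sees a species whether free or bound.
- "The second partner" is partner.
- An order is taken over about fifteen percent of the charge, up and down.

Solve each end, then join them. At the short end the target climbs along a line of slope r, the first reading over its time: 0.0104 M min⁻¹ in the eta run, 0.0121 M min⁻¹ in alpha, 0.0138 M min⁻¹ in epsilon. At the long end take the last reading. Divide that reading by r to get 22.7 min in the eta run, 22.2 min in alpha and 20.6 min in epsilon: this is the coast time τ, the time the first rate, held constant, would need to make the target of the last reading. The eta first reading carries a scatter of 8.16% of its value, so treat the three as one reading.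

The bench rule follows: keep τ and scale r. My rough orders from these first readings are 0.373 in starting material and 0.675 in partner. The partner order puts the beta first rate at 0.0171 M min⁻¹, and the epsilon τ then gives 70.4% of the charge.

Now find the border. Let T be the emptying time, charge over r: 48.0 min in the eta run, 29.3 min in beta. The line reaches the charge when τ equals T. With the epsilon τ, the beta run has τ shorter than T, but their ratio is 0.703, against 0.474 in eta and 0.570 in epsilon. The beta estimate thus lies beyond the runs, and the straight line takes no account of starting material used along it, so take my figure as the high side.

The forecast gives orders of 0.38 (0.15 to 0.65) and 0.72 (0.45 to 1), and 66% for beta (60% to 74%), lower than mine, holding that “Plateaus rise more weakly than rates”.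

The flask gives orders of 0.30 and 0.87, and 66.5% in beta.

    free catalyst + starting material ⇌ catalyst-substrate complex, settled at all times (4.150 M⁻¹)
    catalyst-substrate complex + partner ⇌ ternary complex, settled at all times (0.2130 M⁻¹)
    ternary complex → target + free catalyst (4.908 min⁻¹)
    partner → lost reagent (0.02004 min⁻¹)
    free catalyst + target → spent catalyst + target (0.4086 M⁻¹ min⁻¹)

Divide the beta target at 62 min by the estimated first rate and τ comes to 19.4 min. Now take the beta run in which free catalyst is not lost to spent catalyst: at 62 min it reaches 91.5% against 66.5%, and its τ, reckoned the same way, is longer than in the run as it stands, at 26.8 min. The loss of free catalyst to spent catalyst, which target brings about, is the main reason the beta run falls short, and it accounts for 75% of what is missing from the beta yield.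

Readings and results stem from a simulated flask on assumed constants; the scatter is artificial.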